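**Retrosynthetic overview**
- Target 13 is 4'-O-methylcupressuflavone, an 8,8''-biflavone; the last step removes five isopropyl ethers from 12 with BCl3 and leaves the 4'-OMe.
- Both pyranone rings (ring C of each flavone unit) are cut at O1–C2, a C–O bond: cyclodehydration of bis(1,3-diketone) 11, which comes from mixed diaryl ester 10 by a double Baker–Venkataraman shift.
- The two different ring B units are put on as aryl ester C–O bonds, one on each phenol oxygen of the symmetric biaryl diol 4, in one flask by a tin-templated hetero-bis-aroylation (the new step).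
- Diol 4 is the ortho–ortho oxidative dimer of 2-hydroxy-4,6-diisopropoxyacetophenone 3, made from phloroacetophenone 1.
- Ring order: ring A of each half comes from 1, then the biaryl bond, then both rings C together; rings B arrive preformed in the aroyl chlorides.

Assumption: the SMILES has no stereocentre and gives no descriptor for the hindered 8,8'' axis, so the compound is made as drawn with the axis unassigned (racemic), and no resolution is included.

**Route**

Step 1
Reactants: 1 2,4,6-trihydroxyacetophenone (phloroacetophenone), 2 2-bromopropane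
Product: 3 1-(2-hydroxy-4,6-diisopropoxyphenyl)ethanone
Conditions: 2 (2.3 equiv), K2CO3 (2.5 equiv), DMF, 60 °C
Reagents that add atoms: 2-bromopropane, CC(C)Br
Why: Williamson ether synthesis in which the 4- and 6-phenoxides are alkylated while the 2-OH, hydrogen-bonded to the acetyl C=O, is the least nucleophilic and stays free; no stereocentre is formed.

Step 2
Reactants: 3 1-(2-hydroxy-4,6-diisopropoxyphenyl)ethanone (two molecules)
Product: 4 3,3'-diacetyl-4,4',6,6'-tetraisopropoxybiphenyl-2,2'-diol (racemic axis)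
Conditions: FeCl3 (anhydrous, 2.2 equiv) on SiO2, CH2Cl2, 0 °C to rt; dilute aq. HCl work-up
Reagents that add atoms: none
Why: Oxidative phenol coupling (phenoxyl-radical dimerisation by trivalent iron) at C3, ortho to the chelated phenol, because the para position C5 is shielded by two isopropoxy groups; the new axis has no assigned configuration and forms as the racemate.

Step 3
Reactants: 4 3,3'-diacetyl-4,4',6,6'-tetraisopropoxybiphenyl-2,2'-diol, 5 dibutyltin oxide, 6 4-methoxybenzoyl chloride, 7 4-isopropoxybenzoyl chloride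
Product: 10 3,3'-diacetyl-4,4',6,6'-tetraisopropoxy-2'-(4-isopropoxybenzoyloxy)biphenyl-2-yl 4-methoxybenzoate, via cyclic dibutylstannylene diether 8 (not isolated), via chlorodibutylstannyl ether mono-anisoate 9 (not isolated)
Conditions: Bu2SnO (1.05 equiv), toluene, reflux, Dean–Stark; then 6 (1.0 equiv), 0 °C to rt; then 7 (1.5 equiv), 4-(dimethylamino)pyridine (0.2 equiv), 60 °C
Reagents that add atoms: 4-methoxybenzoyl chloride, COc1ccc(cc1)C(Cl)=O; 4-isopropoxybenzoyl chloride, CC(C)Oc1ccc(cc1)C(Cl)=O
Why: Proposed new method: tin-templated one-flask hetero-bis-aroylation of a biaryl-2,2'-diol. Bu2SnO ties both phenol oxygens of 4 to one tin in the seven-membered dioxastannepine 8. The first acid chloride cleaves one Sn–O bond to form the first aryl ester C–O bond and leaves the other oxygen as a Bu2Sn(Cl)–OAr in 9. That oxygen, chelated by the neighbouring acetyl and ester carbonyls, is too weak a nucleophile to react with uncatalysed acid chloride at 0 °C, and it is acylated only when the second acid chloride is added with the acyl-transfer catalyst. The two different aroyl groups are therefore placed one per ring without a statistical mixture, and each ester joins the phenol oxygen to the carbon that becomes C2 of a pyranone. The closest known reaction type is dibutylstannylene-acetal monoacylation of aliphatic 1,2- and 1,3-diols, which has not been used to install two different acyl groups on a tetra-ortho-substituted biaryl diol.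

Step 4
Reactants: 10 3,3'-diacetyl-4,4',6,6'-tetraisopropoxy-2'-(4-isopropoxybenzoyloxy)biphenyl-2-yl 4-methoxybenzoate
Product: 12 5,5'',7,7'',4'''-penta-O-isopropyl-4'-O-methylcupressuflavone, via bis(1,3-diketone) 11 (not isolated)
Conditions: LiN(SiMe3)2 (6 equiv), THF, −78 to −10 °C; AcOH quench, evaporate; then H2SO4 (cat.), AcOH, 90 °C
Reagents that add atoms: none
Why: Double Baker–Venkataraman rearrangement (each acetyl enolate takes the aroyl group from the ester oxygen of its own ring through a six-membered transition state) followed by acid-catalysed cyclodehydration, in which the freed 2-OH, the only free phenol on each ring, adds to the aroyl C=O and water is lost, closing both pyranones through O1–C2 and fixing the 8,8'' linkage.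

Step 5
Reactants: 12 5,5'',7,7'',4'''-penta-O-isopropyl-4'-O-methylcupressuflavone
Product: 13 4'-O-methylcupressuflavone (target)
Conditions: BCl3 (1 M in CH2Cl2, 12 equiv), CH2Cl2, −78 to 0 °C; then H2O/MeOH
Reagents that add atoms: none
Why: Lewis-acid ether cleavage in which BCl3 removes the five secondary isopropyl aryl ethers by an SN1-like path at or below 0 °C, while the primary, non-chelated 4'-OMe is inert under these conditions; the axis is untouched.

**Compound list**
1 | 2,4,6-trihydroxyacetophenone (phloroacetophenone) | CC(=O)c1c(O)cc(O)cc1O | starting material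
2 | 2-bromopropane | CC(C)Br | starting material
3 | 1-(2-hydroxy-4,6-diisopropoxyphenyl)ethanone | CC(=O)c1c(O)cc(OC(C)C)cc1OC(C)C | intermediate
4 | 3,3'-diacetyl-4,4',6,6'-tetraisopropoxybiphenyl-2,2'-diol (racemic axis) | CC(=O)c1c(O)c(-c2c(O)c(C(C)=O)c(OC(C)C)cc2OC(C)C)c(OC(C)C)cc1OC(C)C | intermediate
5 | dibutyltin oxide | CCCC[Sn](=O)CCCC | starting material
6 | 4-methoxybenzoyl chloride | COc1ccc(cc1)C(Cl)=O | starting material
7 | 4-isopropoxybenzoyl chloride | CC(C)Oc1ccc(cc1)C(Cl)=O | starting material
8 | cyclic dibutylstannylene diether of 4 (dibenzo[d,f][1,3,2]dioxastannepine, both phenol oxygens on one Bu2Sn) | CCCC[Sn]1(CCCC)Oc2c(C(C)=O)c(OC(C)C)cc(OC(C)C)c2-c2c(OC(C)C)cc(OC(C)C)c(C(C)=O)c2O1 | intermediate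
9 | mono-(4-methoxybenzoate) of 4 whose other phenol oxygen carries Bu2Sn(Cl) | CCCC[Sn](Cl)(CCCC)Oc1c(C(C)=O)c(OC(C)C)cc(OC(C)C)c1-c1c(OC(C)C)cc(OC(C)C)c(C(C)=O)c1OC(=O)c1ccc(OC)cc1 | intermediate
10 | 3,3'-diacetyl-4,4',6,6'-tetraisopropoxy-2'-(4-isopropoxybenzoyloxy)biphenyl-2-yl 4-methoxybenzoate | COc1ccc(cc1)C(=O)Oc1c(C(C)=O)c(OC(C)C)cc(OC(C)C)c1-c1c(OC(C)C)cc(OC(C)C)c(C(C)=O)c1OC(=O)c1ccc(OC(C)C)cc1 | intermediate
11 | bis(1,3-diketone): 1-[2,2'-dihydroxy-4,4',6,6'-tetraisopropoxy-3'-(3-(4-isopropoxyphenyl)-3-oxopropanoyl)biphenyl-3-yl]-3-(4-methoxyphenyl)propane-1,3-dione | COc1ccc(cc1)C(=O)CC(=O)c1c(O)c(-c2c(O)c(C(=O)CC(=O)c3ccc(OC(C)C)cc3)c(OC(C)C)cc2OC(C)C)c(OC(C)C)cc1OC(C)C | intermediate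
12 | 5,7-diisopropoxy-8-[5,7-diisopropoxy-2-(4-isopropoxyphenyl)-4-oxo-4H-chromen-8-yl]-2-(4-methoxyphenyl)-4H-chromen-4-one (penta-O-isopropyl-4'-O-methylcupressuflavone) | COc1ccc(-c2cc(=O)c3c(OC(C)C)cc(OC(C)C)c(-c4c(OC(C)C)cc(OC(C)C)c5c(=O)cc(-c6ccc(OC(C)C)cc6)oc45)c3o2)cc1 | intermediate
13 | 5,7-dihydroxy-8-[5,7-dihydroxy-2-(4-hydroxyphenyl)-4-oxo-4H-chromen-8-yl]-2-(4-methoxyphenyl)-4H-chromen-4-one (4'-O-methylcupressuflavone) | COc1ccc(-c2cc(=O)c3c(O)cc(O)c(-c4c(O)cc(O)c5c(=O)cc(-c6ccc(O)cc6)oc45)c3o2)cc1 | target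

**Step count and risks**

Total steps: 5. Longest linear sequence: 5 (from 1).

The three steps most likely to fail are steps 3, 2 and 4.

Step 3 (new method). The stannylene may not form cleanly from two acetyl-chelated phenols, or tin phenoxides may shuttle aroyl groups between molecules so that the mixture drifts toward a statistical one. The fallback uses plain acylation without a template. It sets out from 4, which is acylated with 0.9 equiv of 6 (Et3N, cat. 4-(dimethylamino)pyridine, CH2Cl2, 0 °C, dilute) to the mono-ester 3,3'-diacetyl-2'-hydroxy-4,4',6,6'-tetraisopropoxybiphenyl-2-yl 4-methoxybenzoate F3. F3 differs strongly in polarity from 4 and from the bis-anisoate and is separated on silica, with 4 recycled. F3 is then acylated with 7 (pyridine, cat. 4-(dimethylamino)pyridine), and the route is rejoined at 10.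

Step 2. Coupling could occur at C5 (para to OH), the dimer could be over-oxidised, or the Lewis acid could strip an isopropyl group. The fallback sets out from 3, which is iodinated ortho to the phenol (N-iodosuccinimide, cat. CF3CO2H, MeCN) to 1-(2-hydroxy-3-iodo-4,6-diisopropoxyphenyl)ethanone F1. F1 is homocoupled in one pot by Miyaura borylation and Suzuki coupling (Pd(OAc)2, 2-dicyclohexylphosphino-2',6'-dimethoxybiphenyl, 0.55 equiv bis(pinacolato)diboron, K3PO4, dioxane/H2O, 90 °C). In that pot half of F1 becomes the pinacol boronate 1-[2-hydroxy-4,6-diisopropoxy-3-(4,4,5,5-tetramethyl-1,3,2-dioxaborolan-2-yl)phenyl]ethanone F2, which cross-couples with the remaining F1. The route is rejoined at 4.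

Step 4. The second acyl shift may stall on the crowded biaryl, or an aroyl group may migrate from one ring's ester oxygen to the other ring's phenoxide before C-acylation, which would lead to a 3-aroylflavone. The fallback is the chalcone route. It sets out from 4, which is condensed with a 1:1 mixture of 4-methoxybenzaldehyde and 4-hydroxybenzaldehyde (KOH, EtOH/H2O, rt to 50 °C, Claisen–Schmidt) to the mixed bis-chalcone (E)-1-[2,2'-dihydroxy-3'-((E)-3-(4-hydroxyphenyl)acryloyl)-4,4',6,6'-tetraisopropoxybiphenyl-3-yl]-3-(4-methoxyphenyl)prop-2-en-1-one F4. This is statistical (at most 50 %), but F4 alone carries one free 4-OH and so separates from the two symmetrical bis-chalcones. Both rings are closed by oxidative cyclisation (cat. I2, DMSO, 130 °C) to 5,5'',7,7''-tetra-O-isopropyl-4'-O-methylcupressuflavone F5, and the four isopropyl groups are removed with BCl3 as in step 5. The route is rejoined at 13.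

**Further compounds**
F1 | step 2 | 1-(2-hydroxy-3-iodo-4,6-diisopropoxyphenyl)ethanone | CC(=O)c1c(O)c(I)c(OC(C)C)cc1OC(C)C
F2 | step 2 | 1-[2-hydroxy-4,6-diisopropoxy-3-(4,4,5,5-tetramethyl-1,3,2-dioxaborolan-2-yl)phenyl]ethanone | CC(=O)c1c(O)c(B2OC(C)(C)C(C)(C)O2)c(OC(C)C)cc1OC(C)C
F3 | step 3 | 3,3'-diacetyl-2'-hydroxy-4,4',6,6'-tetraisopropoxybiphenyl-2-yl 4-methoxybenzoate | COc1ccc(cc1)C(=O)Oc1c(C(C)=O)c(OC(C)C)cc(OC(C)C)c1-c1c(OC(C)C)cc(OC(C)C)c(C(C)=O)c1O
F4 | step 4 | (E)-1-[2,2'-dihydroxy-3'-((E)-3-(4-hydroxyphenyl)acryloyl)-4,4',6,6'-tetraisopropoxybiphenyl-3-yl]-3-(4-methoxyphenyl)prop-2-en-1-one | COc1ccc(/C=C/C(=O)c2c(O)c(-c3c(O)c(C(=O)/C=C/c4ccc(O)cc4)c(OC(C)C)cc3OC(C)C)c(OC(C)C)cc2OC(C)C)cc1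
F5 | step 4 | 5,5'',7,7''-tetra-O-isopropyl-4'-O-methylcupressuflavone (free 4'''-OH) | COc1ccc(-c2cc(=O)c3c(OC(C)C)cc(OC(C)C)c(-c4c(OC(C)C)cc(OC(C)C)c5c(=O)cc(-c6ccc(O)cc6)oc45)c3o2)cc1
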